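**Retrosynthetic overview**
1. The target is cut at the ester into diol 24 and p-coumaric acid 25. The C6 carbinol comes from β-hydroxy ketone 23 by hydroxyl-directed reduction, and C4–OH/C5–H come from enone 19 by directed epoxidation and reductive epoxide opening.
2. Ring A (five-membered, C1–C5) is closed second: the C4–C5 bond is made by ketyl–nitrile cyclisation of cycloheptenone 13, followed by dehydration, isopropyl addition and oxidative 1,3-transposition.
3. Ring B (seven-membered, C1, C5–C10) is closed first. The strategy rests on its C8=C9 alkene lying γ,δ to C5 with quaternary C1 in between (C5–C1–C10–C9=C8), the pattern of a cyclohept-4-enone formed by a [3,3] shift. The C1–C10 bond is cut back to (S,E)-2-vinyl-5-alkylideneoxolane 12.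
4. 12 comes from alkynol 9 by anti iodoetherification of the alkyne and Negishi coupling, which fixes the enol ether geometry without an elimination step. 9 comes from (S)-linalool 4, made from geraniol 1 by Sharpless epoxidation.

Key step: step 9

Remark: locants C1–C10 in all intermediates are those of the target (C1 quaternary fusion carbon, C4 isopropyl carbinol, C5 fusion CH, C6 acyloxy carbon, C8=C9 alkene); for the two centres erased later (C5 of 15, C4 of 18) the SMILES shows the epimer expected to predominate.

**Route**

Step 1
Reactants: 1 geraniol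
Product: 2 (2S,3S)-2,3-epoxygeraniol
Conditions: Ti(OiPr)4 (5 mol %), L-(+)-diethyl tartrate (7 mol %), t-BuOOH, 4 Å MS, CH2Cl2, −20 °C
Reagents that add atoms: tert-butyl hydroperoxide CC(C)(C)OO
Why: Katsuki–Sharpless asymmetric epoxidation, in which the titanium tartrate complex bound to the allylic hydroxyl delivers oxygen to one face of the 2,3-alkene (L-(+)-tartrate gives 2S,3S) and so sets the future C8 centre, while the undirected 6,7-alkene is left alone.

Step 2
Reactants: 2 (2S,3S)-2,3-epoxygeraniol
Product: 3 (2S,3R)-3-(iodomethyl)-2-methyl-2-(4-methylpent-3-en-1-yl)oxirane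
Conditions: PPh3, imidazole, I2, CH2Cl2, 0 °C
Reagents that add atoms: iodine II
Why: Appel-type iodination of the primary alcohol via the alkoxyphosphonium salt, under which the epoxide and both stereocentres are untouched.

Step 3
Reactants: 3 epoxy iodide
Product: 4 (S)-linalool
Conditions: activated Zn dust, EtOH, reflux
Reagents that add atoms: none
Why: Reductive β-elimination, in which zinc inserts into the C–I bond and the organozinc opens the neighbouring epoxide to the transposed tertiary allylic alcohol; the tertiary C–O bond is never broken, so the (S) centre is retained.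

Step 4
Reactants: 4 (S)-linalool
Product: 7 (5S)-5-ethenyl-5-methyloxolan-2-ol (anomer mixture), via ozonide 5 (not isolated), via hydroxy aldehyde 6 (not isolated)
Conditions: O3 (1.0 equiv, Sudan Red 7B end point), CH2Cl2, −78 °C; then PPh3, −78 °C to rt
Reagents that add atoms: ozone [O-][O+]=O
Why: Chemoselective ozonolysis, since the electron-rich trisubstituted alkene reacts much faster than the vinyl group next to the carbinol; reduction of the peroxide frees the γ-hydroxy aldehyde, which closes to the lactol.

Step 5
Reactants: 7 lactol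
Product: 8 (3S)-3-methylhept-1-en-6-yn-3-ol
Conditions: dimethyl (1-diazo-2-oxopropyl)phosphonate, K2CO3, MeOH, 0 °C to rt
Reagents that add atoms: dimethyl (1-diazo-2-oxopropyl)phosphonate CC(=O)C(=[N+]=[N-])P(=O)(OC)OC
Why: Ohira–Bestmann (Seyferth–Gilbert) homologation of the open aldehyde tautomer 6, which is in equilibrium with the lactol under the basic conditions; the tertiary carbinol centre is not involved.

Step 6
Reactants: 8 terminal alkynol
Product: 9 (3S)-3-methyloct-1-en-6-yn-3-ol
Conditions: n-BuLi (2.1 equiv), THF, −78 to −20 °C; MeI (1.1 equiv), −78 °C to rt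
Reagents that add atoms: iodomethane CI
Why: Acetylide alkylation of the alkoxide–acetylide dianion, which is methylated at the far more nucleophilic acetylide carbon while the tertiary lithium alkoxide stays inert in THF.

Step 7
Reactants: 9 methyl alkynol
Product: 10 (2E,5S)-5-ethenyl-2-(1-iodoethylidene)-5-methyloxolane
Conditions: N-iodosuccinimide (1.1 equiv), NaHCO3, MeCN, 0 °C, dark
Reagents that add atoms: N-iodosuccinimide O=C1CCC(=O)N1I
Why: 5-exo-dig iodoetherification (iodocyclisation) of the 4-alkyn-1-ol, in which the tertiary hydroxyl opens the iodine-bridged alkyne anti, placing iodine trans and the methyl cis to the ring oxygen; this fixes the enol ether geometry, and the gem-disubstituted carbinol favours five-membered over 6-endo closure.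

Step 8
Reactants: 10 iodo enol ether; 11 2-cyanoethylzinc bromide
Product: 12 (4E)-4-[(5S)-5-ethenyl-5-methyloxolan-2-ylidene]pentanenitrile
Conditions: Pd(dppf)Cl2 (5 mol %), THF, 40 °C; NaHCO3 work-up, Et3N-deactivated silica
Reagents that add atoms: none
Why: Negishi coupling of an alkenyl iodide with a primary alkylzinc halide, which proceeds with retention at the alkene, so the cyanoethyl arm replaces iodine trans to oxygen and the (E)-tetrasubstituted enol ether results (dppf favours reductive elimination over β-hydride loss).

Step 9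
Reactants: 12 (S,E)-2-vinyl-5-alkylideneoxolane
Product: 13 3-[(1R)-1,4-dimethyl-7-oxocyclohept-3-en-1-yl]propanenitrile
Conditions: PhMe (0.05 M), 2,6-di-tert-butyl-4-methylpyridine (5 mol %), base-washed sealed tube, 180 °C
Reagents that add atoms: none
Why: Thermal [3,3]-sigmatropic (Claisen) shift of the allyl vinyl ether C1=C5–O–C8–C9=C10, in which C1–C10 forms as C8–O breaks; the closest known reaction type is the ring-expanding Claisen rearrangement of 2-vinyl-5-alkylideneoxolanes to cyclohept-4-enones, which tolerates a fully substituted enol ether terminus. Ring B closes by ring expansion of the oxolane through a bridged six-centre array held by the C6–C7 tether (commonly drawn boat-like), suprafacial on both three-atom units, and this delivers the cis C8=C9 alkene and the C5 ketone. The new quaternary centre C1 is set by chirality transfer from (S)-C8, because the vinyl group can reach the C5=C1 bond only on its own side of the oxolane. With the (E) geometry placing methyl cis to the ring oxygen and the cyanoethyl arm cis to C6, that face gives (R)-C1. The step needs the enol ether to keep its E and exocyclic form up to the rearrangement temperature, which the acid-free, base-buffered medium should secure since no thermal E/Z pathway exists. Formation of the C=O bond makes the shift irreversible.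

Step 10
Reactants: 13 keto nitrile
Product: 15 (1R,5R)-5-hydroxy-1,8-dimethyl 5–7 bicyclic 4-ketone (cis-fused α-ketol, C5–OH cis to C1–CH3, C8=C9), via hydroxy imine 14 (not isolated)
Conditions: SmI2 (3 equiv), t-BuOH (2 equiv), THF, visible light, rt; then dilute aq HCl, 0 °C
Reagents that add atoms: water O
Why: Reductive ketyl–nitrile coupling, in which the C5 ketyl adds 5-exo-dig to the nitrile carbon C4 to close ring A and the imine is hydrolysed to the α-ketol; the tether reaches C5 only from its own side, so the cis-fused ketol is expected, a centre erased in step 11.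

Step 11
Reactants: 15 α-ketol
Product: 16 (1R)-1,8-dimethyl 5–7 bicyclic 4-ketone with C5=C6 and C8=C9
Conditions: Burgess reagent (methyl N-(triethylammoniosulfonyl)carbamate), PhMe, 70 °C
Reagents that add atoms: none
Why: Burgess dehydration (syn elimination of the sulfamate ester) of the tertiary alcohol, where C6 carries the only β-hydrogens (C1 is quaternary, C4 a carbonyl), so only the conjugated C5=C6 enone can form.

Step 12
Reactants: 16 enone; 17 isopropylmagnesium chloride
Product: 18 (1R,4R)-4-isopropyl-1,8-dimethyl 5–7 bicyclic 4-ol with C5=C6 and C8=C9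
Conditions: LaCl3·2LiCl (0.3 equiv), THF, 0 °C; aq NH4Cl
Reagents that add atoms: none
Why: 1,2-Addition of the Grignard reagent to the enone carbonyl, with the lanthanum salt suppressing enolisation, β-hydride reduction and conjugate addition; attack anti to the C1 methyl is expected, but either C4 epimer serves because step 13 erases this centre.

Step 13
Reactants: 18 tertiary allylic alcohol
Product: 19 (1R)-4-isopropyl-1,8-dimethyl 5–7 bicyclic 6-ketone with C4=C5 and C8=C9
Conditions: pyridinium chlorochromate [C5H5NH][CrO3Cl] (2.5 equiv), NaOAc, 4 Å MS, CH2Cl2, rt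
Reagents that add atoms: pyridinium chlorochromate [O-][Cr](=O)(=O)Cl.c1cc[nH+]cc1
Why: Babler–Dauben oxidative transposition, in which the chromate ester of the tertiary allylic alcohol shifts [3,3] to C6 and is oxidised to the ketone conjugated with the tetrasubstituted C4=C5 alkene, the acetate buffer guarding against migration of C8=C9.

Step 14
Reactants: 19 enone
Product: 20 (1R,6R)-4-isopropyl-1,8-dimethyl 5–7 bicyclic 6-ol with C4=C5 and C8=C9 (C6–OH on the face of the C1 methyl)
Conditions: (S)-2-methyl-CBS-oxazaborolidine (0.5 equiv), catecholborane (2 equiv), PhMe, −78 °C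
Reagents that add atoms: none
Why: Corey–Bakshi–Shibata reduction, where the oxazaborolidine binds the carbonyl anti to the bulky alkenyl C5 side and sends hydride to the α-face, setting (6R) under reagent control and in line with attack anti to the C1 methyl; catecholborane at −78 °C does not hydroborate C8=C9.

Step 15
Reactants: 20 allylic alcohol
Product: 21 (1R,4R,5S,6R)-4,5-epoxy-4-isopropyl-1,8-dimethyl 5–7 bicyclic 6-ol with C8=C9 (epoxide and C6–OH on the face of the C1 methyl)
Conditions: VO(acac)2 (5 mol %), t-BuOOH (1.5 equiv), PhMe, 0 °C to rt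
Reagents that add atoms: tert-butyl hydroperoxide CC(C)(C)OO
Why: Hydroxyl-directed vanadium-catalysed epoxidation, in which the vanadate ester of the C6 hydroxyl delivers oxygen to the same (β) face of the tetrasubstituted C4=C5 alkene and sets C4 (R) and C5, while the homoallylic C8=C9 alkene reacts more slowly.

Step 16
Reactants: 21 epoxy alcohol
Product: 22 (1R,4R,5R)-4,5-epoxy-4-isopropyl-1,8-dimethyl 5–7 bicyclic 6-ketone with C8=C9
Conditions: Dess–Martin periodinane, pyridine, CH2Cl2, 0 °C to rt
Reagents that add atoms: none
Why: Dess–Martin oxidation of the secondary alcohol under buffered conditions that leave the acid-sensitive tetrasubstituted epoxide and the β,γ-alkene in place.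

Step 17
Reactants: 22 epoxy ketone
Product: 23 (1R,4R,5R)-4-hydroxy-4-isopropyl-1,8-dimethyl 5–7 bicyclic 6-ketone with C8=C9 (trans-fused, C4–OH cis to C1–CH3)
Conditions: SmI2 (2.5 equiv), THF/MeOH, −90 to −78 °C
Reagents that add atoms: none
Why: Reductive opening of the α,β-epoxy ketone by SmI2, in which electron transfer to the ketone and scission of the C5–O bond give the samarium enolate while C4 keeps its oxygen and configuration; protonation at C5 anti to the C1 methyl and to the samarium-bound C4 alkoxide should give the trans-fused (5R) ketone, which also has the isopropyl group trans to C6.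

Step 18
Reactants: 23 β-hydroxy ketone
Product: 24 (1R,4R,5S,6S)-4-isopropyl-1,8-dimethyl 5–7 bicyclic 4,6-diol with C8=C9 (jaeschkeanadiol)
Conditions: Me4NBH(OAc)3 (5 equiv), MeCN/AcOH (1:1), −30 to −20 °C
Reagents that add atoms: none
Why: Evans–Saksena hydroxyl-directed reduction, in which the C4 hydroxyl exchanges an acetate on boron and hydride is delivered intramolecularly to the β-face of the C6 carbonyl, giving the 1,3-anti diol with the new hydroxyl α (6S).

Step 19
Reactants: 25 p-coumaric acid
Product: 27 (E)-3-[4-(tert-butyldimethylsilyloxy)phenyl]prop-2-enoic acid, via bis-silyl derivative 26 (not isolated)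
Conditions: TBSCl (2.3 equiv), imidazole, DMF, rt; then AcOH/THF/H2O, rt
Reagents that add atoms: tert-butyldimethylsilyl chloride CC(C)(C)[Si](C)(C)Cl
Why: Silylation of phenol and acid followed by selective hydrolysis of the much more labile silyl ester, which leaves the aryl silyl ether and the (E)-alkene intact.

Step 20
Reactants: 24 diol; 27 protected acid
Product: 28 C6 (E)-4-(tert-butyldimethylsilyloxy)cinnamate of diol 24
Conditions: DCC (1.5 equiv), DMAP (0.3 equiv), CH2Cl2, rt
Reagents that add atoms: none
Why: Steglich esterification, in which the secondary C6 hydroxyl is acylated through the DMAP-activated O-acylisourea while the hindered tertiary C4 hydroxyl does not react and no stereocentre is touched.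

Step 21
Reactants: 28 silyl-protected ester
Product: 29 target, (1R,4R,5S,6S) C6 p-coumarate
Conditions: Bu4NF (1.1 equiv), AcOH (1.2 equiv), THF, 0 °C
Reagents that add atoms: none
Why: Fluoride-mediated cleavage of the aryl silyl ether, with acetic acid buffering the phenoxide so that the cinnamate ester and the tertiary alcohol survive.

**Compound list**
1 | geraniol | CC(C)=CCC/C(C)=C/CO | starting material
2 | (2S,3S)-2,3-epoxygeraniol | CC(C)=CCC[C@]1(C)O[C@H]1CO | intermediate
3 | (2S,3R)-3-(iodomethyl)-2-methyl-2-(4-methylpent-3-en-1-yl)oxirane | CC(C)=CCC[C@]1(C)O[C@H]1CI | intermediate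
4 | (S)-linalool | C=C[C@](O)(C)CCC=C(C)C | intermediate
5 | secondary ozonide of 4 at the trisubstituted alkene (diastereomer mixture) | C=C[C@](O)(C)CCC1OOC(C)(C)O1 | intermediate (not isolated)
6 | (4S)-4-hydroxy-4-methylhex-5-enal | C=C[C@](O)(C)CCC=O | intermediate (not isolated)
7 | (5S)-5-ethenyl-5-methyloxolan-2-ol (anomer mixture) | C=C[C@]1(C)CCC(O)O1 | intermediate
8 | (3S)-3-methylhept-1-en-6-yn-3-ol | C=C[C@](O)(C)CCC#C | intermediate
9 | (3S)-3-methyloct-1-en-6-yn-3-ol | C=C[C@](O)(C)CCC#CC | intermediate
10 | (2E,5S)-5-ethenyl-2-(1-iodoethylidene)-5-methyloxolane | C=C[C@]1(C)CC/C(=C(/C)I)O1 | intermediate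
11 | 2-cyanoethylzinc bromide | N#CCC[Zn]Br | starting material
12 | (4E)-4-[(5S)-5-ethenyl-5-methyloxolan-2-ylidene]pentanenitrile | C=C[C@]1(C)CC/C(=C(/C)CCC#N)O1 | intermediate (key-step precursor)
13 | 3-[(1R)-1,4-dimethyl-7-oxocyclohept-3-en-1-yl]propanenitrile | CC1=CC[C@@](C)(CCC#N)C(=O)CC1 | intermediate (key-step product)
14 | (1R,5R)-4-imino-1,8-dimethyl 5–7 bicyclic 5-ol with C8=C9 | CC1=CC[C@@]2(C)CCC(=N)[C@@]2(O)CC1 | intermediate (not isolated)
15 | (1R,5R)-5-hydroxy-1,8-dimethyl 5–7 bicyclic 4-ketone with C8=C9 | CC1=CC[C@@]2(C)CCC(=O)[C@@]2(O)CC1 | intermediate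
16 | (1R)-1,8-dimethyl 5–7 bicyclic 4-ketone with C5=C6 and C8=C9 | CC1=CC[C@@]2(C)CCC(=O)C2=CC1 | intermediate
17 | isopropylmagnesium chloride | CC(C)[Mg]Cl | starting material
18 | (1R,4R)-4-isopropyl-1,8-dimethyl 5–7 bicyclic 4-ol with C5=C6 and C8=C9 | CC1=CC[C@@]2(C)CC[C@@](O)(C(C)C)C2=CC1 | intermediate
19 | (1R)-4-isopropyl-1,8-dimethyl 5–7 bicyclic 6-ketone with C4=C5 and C8=C9 | CC1=CC[C@@]2(C)CCC(C(C)C)=C2C(=O)C1 | intermediate
20 | (1R,6R)-4-isopropyl-1,8-dimethyl 5–7 bicyclic 6-ol with C4=C5 and C8=C9 | CC1=CC[C@@]2(C)CCC(C(C)C)=C2[C@H](O)C1 | intermediate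
21 | (1R,4R,5S,6R)-4,5-epoxy-4-isopropyl-1,8-dimethyl 5–7 bicyclic 6-ol with C8=C9 | CC1=CC[C@@]2(C)CC[C@]3(C(C)C)O[C@]23[C@H](O)C1 | intermediate
22 | (1R,4R,5R)-4,5-epoxy-4-isopropyl-1,8-dimethyl 5–7 bicyclic 6-ketone with C8=C9 | CC1=CC[C@@]2(C)CC[C@]3(C(C)C)O[C@]23C(=O)C1 | intermediate
23 | (1R,4R,5R)-4-hydroxy-4-isopropyl-1,8-dimethyl 5–7 bicyclic 6-ketone with C8=C9 | CC1=CC[C@@]2(C)CC[C@@](O)(C(C)C)[C@@H]2C(=O)C1 | intermediate
24 | (1R,4R,5S,6S)-4-isopropyl-1,8-dimethyl 5–7 bicyclic 4,6-diol with C8=C9 (jaeschkeanadiol) | CC1=CC[C@@]2(C)CC[C@@](O)(C(C)C)[C@@H]2[C@@H](O)C1 | intermediate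
25 | p-coumaric acid | O=C(O)/C=C/c1ccc(O)cc1 | starting material
26 | tert-butyldimethylsilyl (E)-3-[4-(tert-butyldimethylsilyloxy)phenyl]prop-2-enoate | CC(C)(C)[Si](C)(C)OC(=O)/C=C/c1ccc(O[Si](C)(C)C(C)(C)C)cc1 | intermediate (not isolated)
27 | (E)-3-[4-(tert-butyldimethylsilyloxy)phenyl]prop-2-enoic acid | O=C(O)/C=C/c1ccc(O[Si](C)(C)C(C)(C)C)cc1 | intermediate
28 | C6 (E)-4-(tert-butyldimethylsilyloxy)cinnamate of 24 | CC1=CC[C@@]2(C)CC[C@@](O)(C(C)C)[C@@H]2[C@@H](OC(=O)/C=C/c2ccc(O[Si](C)(C)C(C)(C)C)cc2)C1 | intermediate
29 | target, (1R,4R,5S,6S) C6 p-coumarate | CC1=CC[C@@]2(C)CC[C@@](O)(C(C)C)[C@@H]2[C@@H](OC(=O)/C=C/c2ccc(O)cc2)C1 | target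

**Counts**
Total step count: 21. Longest linear sequence: 20 steps (steps 1–18, 20 and 21).

**Steps most likely to fail**

Step 9. The tetrasubstituted enol ether may lose its E and exocyclic form before the sigmatropic shift, through trace-acid E/Z or exo-to-endo isomerisation. Chirality transfer to C1 would then be eroded, or the endocyclic dihydrofuran, which cannot rearrange, would accumulate. The fallback sets the quaternary centre by a chiral-amine-controlled Michael addition instead of chirality transfer, and sets out from 9.
- Ph3PAuNTf2 (1 mol %) in CH2Cl2 should give 5-exo-dig hydroalkoxylation to (2Z,5S)-2-ethylidene-5-ethenyl-5-methyloxolane F1.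
- Heating in PhMe at 180 °C should give 2,5-dimethylcyclohept-4-enone F2 by the same ring expansion; its only stereocentre is epimerisable and does not matter.
- Condensation with (R)-1-phenylethylamine (PhMe, Dean–Stark) gives the N-[(1R)-1-phenylethyl] imine F3.
- Its more substituted enamine tautomer should add to acrylonitrile (THF, 50 °C) on the face away from the phenyl group to give the quaternary imine F4.
- Hydrolysis with aqueous AcOH returns to the route at 13.

Step 17. The samarium enolate may be protonated on the β-face, giving the cis-fused C5 epimer, for instance by internal proton delivery from the chelated alkoxide side. Base equilibration afterwards is not an option, because C7 is the more acidic site and the C8=C9 alkene would move into conjugation. The fallback replaces protonation of a planar enolate by stereospecific hydride delivery with inversion, and sets out from 22.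
- LiN(SiMe3)2 and TBSCl in THF at −78 °C should deprotonate C7, the only enolisable position, and give the silyl dienol ether F8.
- Pd2(dba)3·CHCl3, n-Bu3P and HCO2H/Et3N in dioxane at rt: zerovalent palladium should open the alkenyl oxirane at C5 with inversion, and the palladium hydride formed from formate should deliver hydrogen to C5 from the same α-face, giving the hydroxy silyl dienol ether F9.
- Bu4NF/AcOH in THF at 0 °C cleaves the silyl enol ether with protonation at C7 and returns to the route at 23.

Step 10. The hindered ketone may be reduced to the secondary alcohol, or couple intermolecularly, before the ketyl adds to the nitrile. The fallback closes ring A by a carbene-catalysed crossed benzoin reaction, and sets out from 10.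
- Negishi coupling with commercial 2-(1,3-dioxolan-2-yl)ethylzinc bromide under the conditions of step 8 gives (2E,5S)-2-[4-(1,3-dioxolan-2-yl)butan-2-ylidene]-5-ethenyl-5-methyloxolane F5.
- The rearrangement of step 9 gives (2R)-2-[2-(1,3-dioxolan-2-yl)ethyl]-2,5-dimethylcyclohept-4-en-1-one F6.
- PPTS in acetone/H2O frees 3-[(1R)-1,4-dimethyl-7-oxocyclohept-3-en-1-yl]propanal F7.
- 3-Benzyl-5-(2-hydroxyethyl)-4-methylthiazolium chloride and Et3N in EtOH at 70 °C generate the N-heterocyclic carbene, whose adduct with aldehyde C4 should add to ketone C5, returning to the route at α-ketol 15.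

**Further compounds**
F1 | step 9 | (2Z,5S)-2-ethylidene-5-ethenyl-5-methyloxolane | C=C[C@]1(C)CC/C(=C/C)O1
F2 | step 9 | 2,5-dimethylcyclohept-4-enone | CC1=CCC(C)C(=O)CC1
F3 | step 9 | N-[(1R)-1-phenylethyl] imine of 2,5-dimethylcyclohept-4-enone | CC1=CCC(C)C(CC1)=N[C@H](C)c1ccccc1
F4 | step 9 | N-[(1R)-1-phenylethyl] imine of 13 | CC1=CC[C@@](C)(CCC#N)C(CC1)=N[C@H](C)c1ccccc1
F5 | step 10 | (2E,5S)-2-[4-(1,3-dioxolan-2-yl)butan-2-ylidene]-5-ethenyl-5-methyloxolane | C=C[C@]1(C)CC/C(=C(/C)CCC2OCCO2)O1
F6 | step 10 | (2R)-2-[2-(1,3-dioxolan-2-yl)ethyl]-2,5-dimethylcyclohept-4-en-1-one | CC1=CC[C@@](C)(CCC2OCCO2)C(=O)CC1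
F7 | step 10 | 3-[(1R)-1,4-dimethyl-7-oxocyclohept-3-en-1-yl]propanal | CC1=CC[C@@](C)(CCC=O)C(=O)CC1
F8 | step 17 | (1R,4R,5R)-6-(tert-butyldimethylsilyloxy)-4,5-epoxy-4-isopropyl-1,8-dimethyl 5–7 bicycle with C6=C7 and C8=C9 | CC1=CC[C@@]2(C)CC[C@]3(C(C)C)O[C@]23C(O[Si](C)(C)C(C)(C)C)=C1
F9 | step 17 | (1R,4R,5R)-6-(tert-butyldimethylsilyloxy)-4-isopropyl-1,8-dimethyl 5–7 bicyclic 4-ol with C6=C7 and C8=C9 | CC1=CC[C@@]2(C)CC[C@@](O)(C(C)C)[C@@H]2C(O[Si](C)(C)C(C)(C)C)=C1
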